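The vessel starts with the solid reagent undissolved, and what to watch in it is how much target survives: each side product is made from one target.

all flasks: starting material 0.020 M

| run | solid reagent | remark | time |
|---|---|---|---|
| Tuesday's | 0.034 M | run made earlier |  |
| Monday's | 0.053 M | run made earlier |  |
| flask | 0.0240 M |  | 8.0 h |

| run | time / h | isomer of the product / % | target / % | starting material / % |
|---|---|---|---|---|
| Tuesday's | 0.667 | 5.8 | 6.3 | 84.8 |
| Tuesday's | 1.33 | 10.8 | 10.3 | 63.5 |
| Tuesday's | 2.00 | 15.6 | 12.0 | 46.1 |
| Tuesday's | 3.00 | 18.3 | 13.7 | 29.4 |
| Tuesday's | 4.00 | 20.4 | 14.1 | 19.7 |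
| Tuesday's | 5.00 | 20.2 | 13.1 | 14.5 |
| Monday's | 0.250 | 1.0 | 2.9 | 97.6 |
| Monday's | 0.667 | 4.8 | 6.0 | 85.1 |
| Monday's | 1.33 | 10.5 | 9.3 | 64.4 |
| Monday's | 2.00 | 15.5 | 11.7 | 46.8 |
| Monday's | 3.00 | 19.1 | 13.4 | 29.9 |
| Monday's | 4.00 | 19.2 | 12.5 | 19.7 |
| Monday's | 5.00 | 20.3 | 12.9 | 14.2 |

(standard deviation of a reading: 0.5 percentage points)

- ratio of isomer of the product to target at 10 min
- ratio of isomer of the product to target at 1.0 h
- ratio of isomer of the product to target at 8.0 h

- a species is counted by the starting material in it: one side product counts as two
- given per volume of solution although it is solid: solid reagent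
- what may be going on: starting material + coupling partner <-> target; starting material + coupling partner <-> isomer of the product; starting material + target -> side product; solid reagent <-> coupling partner
- at the start none of the solid reagent is in solution

I worked with what is left. Each side product holds one target, so target ever made is target plus half the side product, and target over that sum is the fraction of target left, 0.334 in Tuesday's run at 5.00 h.

ratio = (isomer of the product per target ever made) / (fraction of target left)

The first setting is the solid charge. By hand, less solid should mean less coupling partner and slower loss of starting material. But at 3.00 h Monday's run held 29.9 % of its starting material and Tuesday's 29.4 %, and Tuesday's run had used 0.0119 M of coupling partner by 5.00 h, half of the new flask's charge, not counting what stood dissolved. So I reckoned the new flask as a copy of those runs.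

The second setting is time. Tuesday's isomer per target ever made was 0.620 at 2.00 h, the selectivity factor. With the fraction left set to one, that is my ratio at 10 min. At 1.0 h, halfway between two samplings, the fraction left is 0.678, which gives 0.915. Continuing Tuesday's proportional rise of the ratio from 3.00 h to 5.00 h gives 1.91 at 8.0 h.

The forecast gave 0.45, 1 and 1.9, lower than mine at the first time and level at the last, noting: “The 8 h value is the least certain”.

The flask gave 0.662, 0.947 and 1.66.

    starting material + coupling partner ⇌ target (K = 209 M⁻¹, k = 0.535 M⁻¹ min⁻¹)
    starting material + coupling partner ⇌ isomer of the product (K = 157 M⁻¹, k = 0.328 M⁻¹ min⁻¹)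
    starting material + target → side product (k = 1.11 M⁻¹ min⁻¹)
    solid reagent ⇌ coupling partner, rate k4*(cs4 - [coupling partner]) while solid is left; crystals form when [coupling partner] > cs4 (solubility = 8.60 mM, k = 0.0513 min⁻¹)

Up to 8.0 h in this flask, the making of target turned over 42.3 % net of the starting material charged, and the loss of target to side product 31.4 %. So the fraction of target left in this flask was 0.257 at 8.0 h, lower than the 0.334 read in Tuesday's run at 5.00 h, while the isomer's net turnover stood at 18.1 %. In the neighbour flask with 0.012 M of starting material, the fraction left at 8.0 h was 0.365 and the ratio 1.30.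

The runs were generated by integration with made-up constants.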